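The 2-methyl-6-alkyl-1,4-benzoquinone is left until the last step and made from a four-membered ring: quinone C1(=O), C2(Me), C3(H) and C4(=O) are the four carbons of a 4-alkynyl-4-hydroxy-2-methylcyclobut-2-enone, and C5/C6 are its two alkyne carbons, so the propargylic CH2 of a 1,4-enyne becomes the CH2 between quinone and E-alkene. Thermal 4π-opening and ring closure of the enynyl ketene (Moore rearrangement) give the quinone directly, unprotected, from a precursor that already holds both ketones. The cyclobutenone comes from diisopropyl squarate; the cis-1,2-dimethylcyclopentane with its two quaternary centres comes from a meso bicyclo[3.3.0]octanone by enantioselective enolisation and ozonolysis.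

Key step: step 16

Assumption (step 4): the amide enantiomer is taken to be the one that selects the enantiotopic methylene leading to enol ether 6 as drawn; the two enantiomers of the amide are equally available.
Remark: the carbinol carbons made in steps 6, 8 and 13 are carried as epimer mixtures (no descriptor in the SMILES) and all become sp2 carbons by steps 14–16. Compounds 2 and 3 are racemic (one enantiomer drawn) and 4 is meso.

Step 1
Reactants: 1 1,2-dimethylcyclopentene
Product: 2 cis-7,7-dichloro-1,5-dimethylbicyclo[3.2.0]heptan-6-one (racemic)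
Conditions: Cl3CCOCl, Zn–Cu, POCl3, Et2O, reflux
Reagents that add atoms: trichloroacetyl chloride, ClC(=O)C(Cl)(Cl)Cl
Why: The [2+2] cycloaddition of dichloroketene is suprafacial on the tetrasubstituted alkene, so the two methyl-bearing carbons should become cis ring-fusion quaternary centres in one step.

Step 2
Reactants: 2 cis-7,7-dichloro-1,5-dimethylbicyclo[3.2.0]heptan-6-one
Product: 3 cis-2,2-dichloro-1,5-dimethylbicyclo[3.3.0]octan-3-one (racemic)
Conditions: CH2N2, Et2O/MeOH, 0 °C → rt
Reagents that add atoms: diazomethane, C=[N+]=[N-]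
Why: Diazomethane ring expansion of an α,α-dichlorocyclobutanone (Greene cyclopentanone annulation) should proceed with migration of the non-chlorinated α-carbon with retention, placing the new CH2 next to the second quaternary carbon.

Step 3
Reactants: 3 cis-2,2-dichloro-1,5-dimethylbicyclo[3.3.0]octan-3-one
Product: 4 cis-1,5-dimethylbicyclo[3.3.0]octan-3-one (meso)
Conditions: Zn, AcOH, 70 °C
Reagents that add atoms: none
Why: Zinc reductive dehalogenation of the α,α-dichloroketone should leave a Cs-symmetric ketone whose two α-methylenes are enantiotopic.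

Step 4
Reactants: 4 cis-1,5-dimethylbicyclo[3.3.0]octan-3-one
Product: 6 trimethyl{[(1S,5R)-1,5-dimethylbicyclo[3.3.0]oct-2-en-3-yl]oxy}silane, via lithium enolate 5 (not isolated)
Conditions: C2-symmetric (PhMeCH)2NH (the enantiomer that gives 6), n-BuLi, LiCl, TMSCl (in situ), THF, –100 °C
Reagents that add atoms: chlorotrimethylsilane, C[Si](C)(C)Cl
Why: Enantioselective deprotonation of a meso ketone by a C2-symmetric chiral lithium amide with internal silyl quench (Simpkins–Koga desymmetrisation, established for cis-bicyclo[3.3.0]octan-3-ones) should select one enantiotopic α-CH2 and thereby fix both quaternary centres at once.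

Step 5
Reactants: 6 trimethyl{[(1S,5R)-1,5-dimethylbicyclo[3.3.0]oct-2-en-3-yl]oxy}silane
Product: 8 methyl 2-[(1R,2R)-2-formyl-1,2-dimethylcyclopentyl]acetate, via aldehyde acid 7 (not isolated)
Conditions: O3, CH2Cl2/MeOH, –78 °C; Me2S, → rt; then CH2N2, Et2O, 0 °C
Reagents that add atoms: ozone, [O-][O+]=O; diazomethane, C=[N+]=[N-]
Why: Ozonolysis of the silyl enol ether should cut the former ketone ring so that one quaternary carbon carries CHO and the other CH2CO2H without touching either stereocentre, and the crude acid is esterified with diazomethane.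

Step 6
Reactants: 8 methyl 2-[(1R,2R)-2-formyl-1,2-dimethylcyclopentyl]acetate; 9 1-chloro-3-methylbut-2-ene (prenyl chloride)
Product: 11 (4aR,7aR)-4a,7a-dimethyl-1-(3-methylbut-2-en-1-yl)hexahydrocyclopenta[c]pyran-3(1H)-one, via hydroxy ester alkoxide 10 (not isolated)
Conditions: BaI2, lithium biphenylide, THF, rt; 9, –78 °C; then 8, –78 °C → rt; aq NH4Cl
Reagents that add atoms: none
Why: In a Yamamoto allylbarium addition, prenylbarium chloride should react at its unsubstituted α-carbon with the aldehyde in preference to the ester, giving the linear prenyl carbinol whose alkoxide lactonises onto the ester; the carbinol configuration is not controlled and is removed in step 15.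

Step 7
Reactants: 11 (4aR,7aR)-4a,7a-dimethyl-1-(3-methylbut-2-en-1-yl)hexahydrocyclopenta[c]pyran-3(1H)-one
Product: 12 (4aR,7aR)-4a,7a-dimethyl-1-(3-methylbut-2-en-1-yl)octahydrocyclopenta[c]pyran-3-ol
Conditions: DIBAL-H, CH2Cl2, –78 °C
Reagents that add atoms: none
Why: DIBAL reduction of a lactone at low temperature should stop at the lactol, a masked δ-hydroxy aldehyde.

Step 8
Reactants: 12 (4aR,7aR)-4a,7a-dimethyl-1-(3-methylbut-2-en-1-yl)octahydrocyclopenta[c]pyran-3-ol; 13 3-bromoprop-1-yne (propargyl bromide)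
Product: 14 1-[(1R,2R)-2-(2-hydroxypent-4-yn-1-yl)-1,2-dimethylcyclopentyl]-4-methylpent-3-en-1-ol
Conditions: 13, Zn, THF, 0 °C → rt
Reagents that add atoms: none
Why: In a zinc Barbier propargylation, allenylzinc bromide should add by SE2' to the open hydroxy-aldehyde tautomer of the lactol to give the homopropargylic alcohol; the new carbinol centre is not controlled and is oxidised in step 15.

Step 9
Reactants: 14 1-[(1R,2R)-2-(2-hydroxypent-4-yn-1-yl)-1,2-dimethylcyclopentyl]-4-methylpent-3-en-1-ol
Product: 16 (2E)-6-[(1R,2R)-2-(1-hydroxy-4-methylpent-3-en-1-yl)-1,2-dimethylcyclopentyl]-3-methylhex-2-ene-1,5-diol, via alkenylalane 15 (not isolated)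
Conditions: Me3Al, Cp2ZrCl2, (CH2Cl)2, 0 → 23 °C; then n-BuLi, THF, –78 °C; (CH2O)n, → 23 °C
Reagents that add atoms: trimethylaluminium, C[Al](C)C; formaldehyde (from paraformaldehyde), C=O
Why: Negishi zirconium-catalysed methylalumination should add Me and Al syn across the terminal alkyne with Me on the internal carbon, and the derived alanate is hydroxymethylated with retention, which fixes the E-trisubstituted alkene while the hydroxyls ride as aluminium alkoxides (kept at or below room temperature to avoid chelation-driven isomerisation).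

Step 10
Reactants: 16 (2E)-6-[(1R,2R)-2-(1-hydroxy-4-methylpent-3-en-1-yl)-1,2-dimethylcyclopentyl]-3-methylhex-2-ene-1,5-diol
Product: 17 (4E)-6-bromo-1-[(1R,2R)-2-(1-hydroxy-4-methylpent-3-en-1-yl)-1,2-dimethylcyclopentyl]-4-methylhex-4-en-2-ol
Conditions: NBS, Me2S, CH2Cl2, –30 → 0 °C
Reagents that add atoms: N-bromosuccinimide, O=C1CCC(=O)N1Br
Why: Corey–Kim halogenation should convert only the primary allylic alcohol into the bromide by SN2 on its alkoxysulfonium salt, leaving the two saturated secondary alcohols and the alkene geometry untouched.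

Step 11
Reactants: 17 (4E)-6-bromo-1-[(1R,2R)-2-(1-hydroxy-4-methylpent-3-en-1-yl)-1,2-dimethylcyclopentyl]-4-methylhex-4-en-2-ol
Product: 18 (4E)-1-[(1R,2R)-2-(1-hydroxy-4-methylpent-3-en-1-yl)-1,2-dimethylcyclopentyl]-4-methyloct-4-en-7-yn-2-ol
Conditions: HC≡CMgBr (excess), CuI (cat.), THF, 0 → 45 °C
Reagents that add atoms: ethynylmagnesium bromide, C#C[Mg]Br
Why: Copper-catalysed coupling of an alkynyl Grignard reagent with a primary allylic bromide should give the skipped 1,4-enyne at the unhindered terminus with retention of the E geometry, the excess reagent covering the hydroxyl protons and suppressing double allylation.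

Step 12
Reactants: 19 diisopropyl squarate
Product: 21 3-isopropoxy-4-methylcyclobut-3-ene-1,2-dione, via lithium alkoxide adduct 20 (not isolated)
Conditions: MeLi, THF, –78 °C; TFAA, –78 °C; aq NH4Cl
Reagents that add atoms: methyllithium, [Li]C; water, O
Why: 1,2-Addition of methyllithium to the squarate ester followed by trifluoroacetylation, ionisation and hydrolysis of the vinylogous hemiketal (Liebeskind–Moore squarate protocol) should give the 3-alkoxy-4-methyl dione.

Step 13
Reactants: 18 (4E)-1-[(1R,2R)-2-(1-hydroxy-4-methylpent-3-en-1-yl)-1,2-dimethylcyclopentyl]-4-methyloct-4-en-7-yn-2-ol; 21 3-isopropoxy-4-methylcyclobut-3-ene-1,2-dione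
Product: 23 4-alkynyl-4-hydroxy-3-isopropoxy-2-methylcyclobut-2-en-1-one carrying the enyne chain of 18, via trilithio acetylide 22 (not isolated)
Conditions: n-BuLi (3 equiv), THF, –78 °C; then 21, –78 °C; aq NH4Cl
Reagents that add atoms: none
Why: The lithium acetylide should add 1,2 to the more electrophilic carbonyl of the dione, the one next to the isopropoxy-bearing carbon (the other is a vinylogous ester carbonyl), as in Moore–Liebeskind cyclobutenedione chemistry; the new carbinol centre is irrelevant because it becomes a carbonyl carbon in step 16.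

Step 14
Reactants: 23 4-alkynyl-4-hydroxy-3-isopropoxy-2-methylcyclobut-2-en-1-one with enyne chain
Product: 25 4-alkynyl-4-hydroxy-2-methylcyclobut-2-en-1-one with enyne-diol chain, via reduced tetraol 24 (not isolated)
Conditions: DIBAL-H (excess), THF, –78 → –40 °C; then 1 M HCl, THF, 0 °C
Reagents that add atoms: water, O
Why: 1,2-Reduction of the vinylogous ester carbonyl and acid hydrolysis of the resulting vinylogous hemiacetal (Stork–Danheiser-type reductive 1,3-carbonyl transposition) should move the ketone to the former alkoxy carbon and leave hydrogen at ring C3, a substitution pattern that direct addition to a 3-methylcyclobutenedione would not secure.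

Step 15
Reactants: 25 4-alkynyl-4-hydroxy-2-methylcyclobut-2-en-1-one with enyne-diol chain
Product: 26 4-hydroxy-2-methyl-4-[(4E)-8-[(1R,2R)-1,2-dimethyl-2-(4-methylpent-3-enoyl)cyclopentyl]-5-methyl-7-oxooct-4-en-1-yn-1-yl]cyclobut-2-en-1-one
Conditions: Dess–Martin periodinane, NaHCO3, CH2Cl2, 0 °C → rt
Reagents that add atoms: none
Why: Buffered Dess–Martin oxidation should convert both secondary alcohols into ketones without moving the β,γ-double bonds into conjugation, and it cannot touch the tertiary cyclobutenol.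

Step 16
Reactants: 26 4-hydroxy-2-methyl-4-[(4E)-8-[(1R,2R)-1,2-dimethyl-2-(4-methylpent-3-enoyl)cyclopentyl]-5-methyl-7-oxooct-4-en-1-yn-1-yl]cyclobut-2-en-1-one
Product: 29 2-methyl-6-[(2E)-6-[(1R,2R)-1,2-dimethyl-2-(4-methylpent-3-enoyl)cyclopentyl]-3-methyl-5-oxohex-2-en-1-yl]cyclohexa-2,5-diene-1,4-dione (target), via enynyl ketene 27 (not isolated), via aryl diradical 28 (not isolated)
Conditions: PhMe (5 mM, degassed), 110 °C
Reagents that add atoms: none
Why: Thermal conrotatory 4π ring opening of the cyclobutenone, with the hydroxyl rotating outward, should give enynyl ketene 27 with the alkyne cis to the ketene; the ketene carbon then bonds to the distal alkyne carbon to form aromatic diradical 28, and transfer of the hydroxyl hydrogen to the aryl radical carbon gives the quinone, a net isomerisation that enlarges the four-membered ring by the two alkyne carbons. The closest known reaction is the Moore rearrangement of 4-alkynyl-4-hydroxycyclobutenones. The six-membered ring closes by C1–C6 bond formation in a diradical cycloaromatisation (6-endo attack on the alkyne, Myers–Saito-like), not by 5-exo closure. No stereocentre is formed: the racemic ring carbinol becomes a carbonyl carbon and the two quaternary centres are remote. The step needs six- over five-membered closure and survival of two β,γ-unsaturated ketones; the alkyne terminus carries only a CH2 group, which gives no stabilisation to the exocyclic vinyl radical of the five-ring path, and the conditions are neutral and dilute. The positions of methyl, CH2 and the two ring hydrogens follow from the cyclobutenone substitution fixed in steps 13 and 14.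

Compound list
1 | 1,2-dimethylcyclopentene | CC1=C(C)CCC1 | starting material
2 | cis-7,7-dichloro-1,5-dimethylbicyclo[3.2.0]heptan-6-one (racemic, one enantiomer drawn) | C[C@@]12CCC[C@]1(C)C(=O)C2(Cl)Cl | intermediate
3 | cis-2,2-dichloro-1,5-dimethylbicyclo[3.3.0]octan-3-one (racemic, one enantiomer drawn) | C[C@@]12CCC[C@]1(C)CC(=O)C2(Cl)Cl | intermediate
4 | cis-1,5-dimethylbicyclo[3.3.0]octan-3-one (meso) | C[C@@]12CCC[C@]1(C)CC(=O)C2 | intermediate
5 | lithium (1S,5R)-1,5-dimethylbicyclo[3.3.0]oct-2-en-3-olate | C[C@@]12CCC[C@]1(C)CC(O[Li])=C2 | intermediate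
6 | trimethyl{[(1S,5R)-1,5-dimethylbicyclo[3.3.0]oct-2-en-3-yl]oxy}silane | C[C@@]12CCC[C@]1(C)CC(O[Si](C)(C)C)=C2 | intermediate
7 | 2-[(1R,2R)-2-formyl-1,2-dimethylcyclopentyl]acetic acid (open form drawn) | O=C[C@]1(C)CCC[C@]1(C)CC(=O)O | intermediate
8 | methyl 2-[(1R,2R)-2-formyl-1,2-dimethylcyclopentyl]acetate | O=C[C@]1(C)CCC[C@]1(C)CC(=O)OC | intermediate
9 | 1-chloro-3-methylbut-2-ene (prenyl chloride) | CC(C)=CCCl | starting material
10 | methyl 2-[(1R,2R)-2-(1-hydroxy-4-methylpent-3-en-1-yl)-1,2-dimethylcyclopentyl]acetate (formed as its barium alkoxide, carbinol epimers) | CC(C)=CCC(O)[C@]1(C)CCC[C@]1(C)CC(=O)OC | intermediate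
11 | (4aR,7aR)-4a,7a-dimethyl-1-(3-methylbut-2-en-1-yl)hexahydrocyclopenta[c]pyran-3(1H)-one (C-1 epimers) | CC(C)=CCC2[C@]1(C)CCC[C@]1(C)CC(=O)O2 | intermediate
12 | (4aR,7aR)-4a,7a-dimethyl-1-(3-methylbut-2-en-1-yl)octahydrocyclopenta[c]pyran-3-ol (lactol) | CC(C)=CCC2[C@]1(C)CCC[C@]1(C)CC(O)O2 | intermediate
13 | 3-bromoprop-1-yne (propargyl bromide) | C#CCBr | starting material
14 | 1-[(1R,2R)-2-(2-hydroxypent-4-yn-1-yl)-1,2-dimethylcyclopentyl]-4-methylpent-3-en-1-ol | CC(C)=CCC(O)[C@]1(C)CCC[C@]1(C)CC(O)CC#C | intermediate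
15 | (E)-alkenyldimethylalane of 14 with both hydroxyls as dimethylaluminium alkoxides | CC(C)=CCC(O[Al](C)C)[C@]1(C)CCC[C@]1(C)CC(O[Al](C)C)C/C(C)=C/[Al](C)C | intermediate
16 | (2E)-6-[(1R,2R)-2-(1-hydroxy-4-methylpent-3-en-1-yl)-1,2-dimethylcyclopentyl]-3-methylhex-2-ene-1,5-diol | CC(C)=CCC(O)[C@]1(C)CCC[C@]1(C)CC(O)C/C(C)=C/CO | intermediate
17 | (4E)-6-bromo-1-[(1R,2R)-2-(1-hydroxy-4-methylpent-3-en-1-yl)-1,2-dimethylcyclopentyl]-4-methylhex-4-en-2-ol | CC(C)=CCC(O)[C@]1(C)CCC[C@]1(C)CC(O)C/C(C)=C/CBr | intermediate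
18 | (4E)-1-[(1R,2R)-2-(1-hydroxy-4-methylpent-3-en-1-yl)-1,2-dimethylcyclopentyl]-4-methyloct-4-en-7-yn-2-ol | CC(C)=CCC(O)[C@]1(C)CCC[C@]1(C)CC(O)C/C(C)=C/CC#C | intermediate
19 | diisopropyl squarate (3,4-diisopropoxycyclobut-3-ene-1,2-dione) | CC(C)OC1=C(OC(C)C)C(=O)C1=O | starting material
20 | lithium alkoxide of 4-hydroxy-2,3-diisopropoxy-4-methylcyclobut-2-en-1-one | CC(C)OC1=C(OC(C)C)C(C)(O[Li])C1=O | intermediate
21 | 3-isopropoxy-4-methylcyclobut-3-ene-1,2-dione | CC1=C(OC(C)C)C(=O)C1=O | intermediate
22 | trilithio derivative of 18 (lithium acetylide, two lithium alkoxides) | CC(C)=CCC(O[Li])[C@]1(C)CCC[C@]1(C)CC(O[Li])C/C(C)=C/CC#C[Li] | intermediate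
23 | 4-hydroxy-4-[(4E)-7-hydroxy-8-[(1R,2R)-2-(1-hydroxy-4-methylpent-3-en-1-yl)-1,2-dimethylcyclopentyl]-5-methyloct-4-en-1-yn-1-yl]-3-isopropoxy-2-methylcyclobut-2-en-1-one | CC(C)=CCC(O)[C@]1(C)CCC[C@]1(C)CC(O)C/C(C)=C/CC#CC2(O)C(OC(C)C)=C(C)C2=O | intermediate
24 | 1-[(4E)-7-hydroxy-8-[(1R,2R)-2-(1-hydroxy-4-methylpent-3-en-1-yl)-1,2-dimethylcyclopentyl]-5-methyloct-4-en-1-yn-1-yl]-2-isopropoxy-3-methylcyclobut-2-ene-1,4-diol | CC(C)=CCC(O)[C@]1(C)CCC[C@]1(C)CC(O)C/C(C)=C/CC#CC2(O)C(OC(C)C)=C(C)C2O | intermediate
25 | 4-hydroxy-4-[(4E)-7-hydroxy-8-[(1R,2R)-2-(1-hydroxy-4-methylpent-3-en-1-yl)-1,2-dimethylcyclopentyl]-5-methyloct-4-en-1-yn-1-yl]-2-methylcyclobut-2-en-1-one | CC(C)=CCC(O)[C@]1(C)CCC[C@]1(C)CC(O)C/C(C)=C/CC#CC2(O)C=C(C)C2=O | intermediate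
26 | 4-hydroxy-2-methyl-4-[(4E)-8-[(1R,2R)-1,2-dimethyl-2-(4-methylpent-3-enoyl)cyclopentyl]-5-methyl-7-oxooct-4-en-1-yn-1-yl]cyclobut-2-en-1-one | CC(C)=CCC(=O)[C@]1(C)CCC[C@]1(C)CC(=O)C/C(C)=C/CC#CC2(O)C=C(C)C2=O | intermediate
27 | enynyl ketene from 4π-opening of 26 (hydroxyl outward, alkyne cis to the ketene) | CC(C)=CCC(=O)[C@]1(C)CCC[C@]1(C)CC(=O)C/C(C)=C/CC#C/C(O)=C\C(C)=C=O | intermediate
28 | aromatic 1,4-diradical (phenoxyl and aryl σ-radical) | CC(C)=CCC(=O)[C@]1(C)CCC[C@]1(C)CC(=O)C/C(C)=C/CC1=[C]C(O)=CC(C)=C1[O] | intermediate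
29 | 2-methyl-6-[(2E)-6-[(1R,2R)-1,2-dimethyl-2-(4-methylpent-3-enoyl)cyclopentyl]-3-methyl-5-oxohex-2-en-1-yl]cyclohexa-2,5-diene-1,4-dione | CC(C)=CCC(=O)[C@]1(C)CCC[C@]1(C)CC(=O)C/C(C)=C/CC1=CC(=O)C=C(C)C1=O | target

Total step count: 16. Longest linear sequence: 15 (steps 1–11 and 13–16); step 12 is a one-step branch.

Steps most likely to fail

Step 16. The ring-opened ketene may partition into five-membered closure, or the aryl radical may abstract allylic hydrogen from the side chain and start oligomerisation. The fallback sets out from 26 and keeps the four-to-six ring enlargement but makes it closed-shell. Semi-hydrogenation of the alkyne (Lindlar catalyst, quinoline, H2, EtOAc) should give the (Z)-alkenylcyclobutenone F1. Heating F1 in toluene at about 100 °C should cause 4π-opening, 6π-electrocyclisation and enolisation (the alkenyl variant of the cyclobutenone ring expansion) to give the hydroquinone F2, which is oxidised with Ag2O in ether. The fallback comes back to the route at 29.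

Step 4. The flanking quaternary methyl groups may slow the deprotonation and erode the discrimination between the enantiotopic methylenes. The fallback sets out from 4 and replaces the chiral base by a covalent auxiliary. Ketalisation with anti-pentane-2,4-diol (PPTS, benzene, Dean–Stark) should give the spiroketal F3, in which the two α-methylenes are diastereotopic. Triisobutylaluminium (CH2Cl2, 0 °C) should cleave one C–O bond with removal of one of these protons (Yamamoto chiral-acetal cleavage) to give the hydroxyalkyl enol ether F4; the diol enantiomer is chosen so that the double bond lies as in 6. Ozonolysis with Me2S work-up gives the aldehyde ester F5, which under the conditions of step 6 (one further equivalent of the barium reagent for the free hydroxyl) lactonises with loss of the diol. The fallback comes back to the route at 11.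

Step 13. The trilithio species may aggregate and react incompletely, or its alkoxides may transfer a proton from the ring methyl of the dione instead of allowing carbonyl addition. The fallback sets out from 18 and masks the hydroxyls for two steps. Silylation (TESCl, imidazole, DMF) should give the bis(triethylsilyl) ether F6. Deprotonation of F6 at the alkyne terminus with one equivalent of n-BuLi and addition to 21 gives the adduct F7. DIBAL reduction gives the diol F8 (not isolated), and 1 M HCl in THF then effects the carbonyl transposition and removes both silyl groups. The fallback comes back to the route at 25.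

Further compounds
F1 | step 16 | 4-hydroxy-2-methyl-4-[(1Z,4E)-8-[(1R,2R)-1,2-dimethyl-2-(4-methylpent-3-enoyl)cyclopentyl]-5-methyl-7-oxoocta-1,4-dien-1-yl]cyclobut-2-en-1-one | CC(C)=CCC(=O)[C@]1(C)CCC[C@]1(C)CC(=O)C/C(C)=C/C/C=C\C2(O)C=C(C)C2=O
F2 | step 16 | 2-methyl-6-[(2E)-6-[(1R,2R)-1,2-dimethyl-2-(4-methylpent-3-enoyl)cyclopentyl]-3-methyl-5-oxohex-2-en-1-yl]benzene-1,4-diol | CC(C)=CCC(=O)[C@]1(C)CCC[C@]1(C)CC(=O)C/C(C)=C/Cc1cc(O)cc(C)c1O
F3 | step 4 | spiroketal of 4 with anti-pentane-2,4-diol (one enantiomer; diol unit drawn without its configuration in F3–F5) | C[C@@]12CCC[C@]1(C)CC1(C2)OC(C)CC(C)O1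
F4 | step 4 | anti-4-{[(1S,5R)-1,5-dimethylbicyclo[3.3.0]oct-2-en-3-yl]oxy}pentan-2-ol | C[C@@]12CCC[C@]1(C)CC(OC(C)CC(C)O)=C2
F5 | step 4 | anti-4-hydroxypentan-2-yl 2-[(1R,2R)-2-formyl-1,2-dimethylcyclopentyl]acetate | O=C[C@]1(C)CCC[C@]1(C)CC(=O)OC(C)CC(C)O
F6 | step 13 | bis(triethylsilyl) ether of 18 | CC(C)=CCC(O[Si](CC)(CC)CC)[C@]1(C)CCC[C@]1(C)CC(O[Si](CC)(CC)CC)C/C(C)=C/CC#C
F7 | step 13 | bis(triethylsilyl) ether of 23 | CC(C)=CCC(O[Si](CC)(CC)CC)[C@]1(C)CCC[C@]1(C)CC(O[Si](CC)(CC)CC)C/C(C)=C/CC#CC2(O)C(OC(C)C)=C(C)C2=O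
F8 | step 13 | bis(triethylsilyl) ether of 24 | CC(C)=CCC(O[Si](CC)(CC)CC)[C@]1(C)CCC[C@]1(C)CC(O[Si](CC)(CC)CC)C/C(C)=C/CC#CC2(O)C(OC(C)C)=C(C)C2O
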